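**Retrosynthetic overview**
1. (R)-Plastochromenol-8 ⇒ open the O1–C2 bond (retro-oxa-6π) ⇒ (Z)-hydroxy-o-quinone methide. This is the C1′-H→O tautomer of plastoquinone-9, and target and quinone are isomers (C53H80O2).
2. Tautomerisation and electrocyclisation run under a chiral bifunctional base, so the pyran ring and the only stereocentre (C2, R) form together in the last operation.
3. Plastoquinone-9 ⇒ plastoquinol-9 (oxidation) ⇒ aromatic C-prenylation of 2,3-dimethylhydroquinone with all-E-solanesol, which supplies the C45 chain with its geometry intact.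
4. Ring order: the benzene ring is bought. The 2H-pyran is the only ring formed, and it is formed last.

Target read-out: 2H-chromen-6-ol with 7,8-dimethyl, 5-H, 2-methyl and a C40 octaprenyl-type side chain at C2 (seven E alkenes plus the terminal isopropylidene). C2 is R, with priorities O > C3 > side-chain CH2 > CH3.

Assumption: the sense of induction in step 3 cannot be predicted with certainty. Of the commercial quinidine- and quinine-derived squaramides, the pseudo-enantiomer that furnishes the (R)-product is the one used, as checked in the first analytical run (chiral HPLC/ECD).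

Step 1
Reactants: 1 2,3-dimethylhydroquinone; 2 all-E-solanesol
Product: 3 plastoquinol-9 (2,3-dimethyl-5-[(all-E)-solanesyl]benzene-1,4-diol)
Conditions: 1 (3 equiv), BF3·OEt2 (0.3 equiv), 1,4-dioxane, 15–20 °C, Ar, slow addition of 2, 3 h; hexane/aq. MeOH partition removes excess 1
Reagents that add atoms: none
Why: Friedel–Crafts allylation, in which BF3 ionises the allylic alcohol and the electron-rich hydroquinone captures the solanesyl cation at its primary terminus; the two free ring positions of 1 are equivalent so only one regioisomer can form, excess 1 suppresses bis-alkylation, dioxane-buffered BF3 at ≤20 °C neither protonates the isolated trisubstituted alkenes nor closes the chroman, and no stereocentre is formed.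

Step 2
Reactants: 3 plastoquinol-9
Product: 4 plastoquinone-9 (2,3-dimethyl-5-[(all-E)-solanesyl]-1,4-benzoquinone)
Conditions: Ag2O (2 equiv), Na2SO4, Et2O, rt, 1 h, dark; neutral SiO2 (no alumina); recrystallise from acetone, −20 °C
Reagents that add atoms: none
Why: Two-electron hydroquinone-to-quinone oxidation on neutral heterogeneous Ag2O leaves all nine alkenes untouched, and crystallisation removes the minor 2′Z isomer from step 1, which matters because it would give the opposite enantiomer in step 3; no stereocentre is formed.

Step 3
Reactants: 4 plastoquinone-9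
Product: 6 (R)-plastochromenol-8, via hydroxy-o-quinone methide 5 (not isolated)
Conditions: 3-{[3,5-bis(trifluoromethyl)phenyl]amino}-4-[(6′-methoxycinchonan-9-yl)amino]cyclobut-3-ene-1,2-dione (20 mol %, 9-epi-quinidine or 9-epi-quinine series, whichever delivers the (R)-product), PhMe–CH2Cl2 9:1 (0.1 M), 23 °C, Ar, dark, 72 h
Reagents that add atoms: none
Why: Proposed new method: the quinuclidine nitrogen removes one of the two enantiotopic C1′–H protons of the squaramide-bound quinone (vinylogous γ-deprotonation) and the proton is returned to the remote C1 oxygen, giving the (6Z,2′E)-hydroxy-o-quinone methide 5, whose O=C4–C5=C1′–C2′=C3′ oxatriene closes by a thermally allowed disrotatory oxa-6π electrocyclisation driven by re-aromatisation; because 5 is created only inside the catalyst complex (squaramide N–H···O=C4, ammonium over C1′) and its s-cis form is expected to close faster than it can escape, the catalyst covers one face of the planar ring, the C2′=C3′ terminus can lift only toward the open face, this fixes the helicity of the oxatriene, and with the 2′E geometry O4 bonds to the Re face of C3′ to give the (R)-quaternary centre; the closest known reaction types are the racemic amine-mediated (pyridine, Et3N) prenylquinone-to-chromenol isomerisation, bifunctional cinchona catalysis of dienolates generated from 2-alkylquinones, and catalytic asymmetric 6π electrocyclisations under chiral ion-pair or hydrogen-bond control.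

**Compound list**
1 | 2,3-dimethylhydroquinone (2,3-dimethylbenzene-1,4-diol) | Cc1c(C)c(O)ccc1O | starting material
2 | all-E-solanesol ((2E,6E,10E,14E,18E,22E,26E,30E)-3,7,11,15,19,23,27,31,35-nonamethylhexatriaconta-2,6,10,14,18,22,26,30,34-nonaen-1-ol) | CC(C)=CCC/C(C)=C/CC/C(C)=C/CC/C(C)=C/CC/C(C)=C/CC/C(C)=C/CC/C(C)=C/CC/C(C)=C/CC/C(C)=C/CO | starting material
3 | plastoquinol-9 (2,3-dimethyl-5-[(all-E)-solanesyl]benzene-1,4-diol) | CC(C)=CCC/C(C)=C/CC/C(C)=C/CC/C(C)=C/CC/C(C)=C/CC/C(C)=C/CC/C(C)=C/CC/C(C)=C/CC/C(C)=C/Cc1cc(O)c(C)c(C)c1O | intermediate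
4 | plastoquinone-9 (2,3-dimethyl-5-[(all-E)-solanesyl]-1,4-benzoquinone) | CC(C)=CCC/C(C)=C/CC/C(C)=C/CC/C(C)=C/CC/C(C)=C/CC/C(C)=C/CC/C(C)=C/CC/C(C)=C/CC/C(C)=C/CC1=CC(=O)C(C)=C(C)C1=O | intermediate
5 | hydroxy-o-quinone methide ((6Z)-4-hydroxy-2,3-dimethyl-6-[(2E, all-E)-solanesylidene]cyclohexa-2,4-dien-1-one; side chain syn to C=O) | CC(C)=CCC/C(C)=C/CC/C(C)=C/CC/C(C)=C/CC/C(C)=C/CC/C(C)=C/CC/C(C)=C/CC/C(C)=C/CC/C(C)=C/C=C1/C=C(O)C(C)=C(C)C1=O | intermediate
6 | (R)-plastochromenol-8 ((2R)-2,7,8-trimethyl-2-[(3E,7E,11E,15E,19E,23E,27E)-4,8,12,16,20,24,28,32-octamethyltritriaconta-3,7,11,15,19,23,27,31-octaen-1-yl]-2H-chromen-6-ol) | CC(C)=CCC/C(C)=C/CC/C(C)=C/CC/C(C)=C/CC/C(C)=C/CC/C(C)=C/CC/C(C)=C/CC/C(C)=C/CC[C@]1(C)C=Cc2cc(O)c(C)c(C)c2O1 | target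

**Total step count:** 3. **Longest linear sequence:** 3.

**Steps most likely to fail**

Step 3 (highest risk). The concerns are slow turnover with a tertiary-amine base, and low ee if 5 leaves the catalyst before it closes.

The fallback replaces asymmetric catalysis by resolution with recycling. It sets out from 4, which is refluxed in pyridine under Ar. This is the achiral amine-mediated tautomerisation/oxa-6π through 5, and it gives 6 together with (S)-plastochromenol-8 F1 as the racemate. The two are separated by preparative chiral SFC/HPLC on an amylose tris(3,5-dimethylphenylcarbamate) phase. F1 is racemised by 365 nm irradiation in toluene (reversible retro-oxa-6π through 5) and fed back to the column. The fallback comes back to the route at 6.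

Step 1. The concerns are a modest yield, 2′E/Z scrambling through the allyl cation, bis-alkylation, and acid-induced chroman or polyene cyclisation.

The fallback replaces the cationic arylation by an SN2 coupling of an aryl metal.
- It sets out from 2. PBr3 (0.4 equiv) with catalytic pyridine in Et2O–hexane at 0 °C gives solanesyl bromide F2 with the 2E geometry retained.
- Commercial 1,4-dimethoxy-2,3-dimethylbenzene F3 is ortho-lithiated (n-BuLi, TMEDA, Et2O, 0 °C) to (2,5-dimethoxy-3,4-dimethylphenyl)lithium F4.
- F4 is coupled with F2 under CuBr·SMe2 catalysis (10 mol %, THF, −40 → 0 °C) to plastoquinol-9 dimethyl ether F5.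
- Oxidative demethylation (CAN, MeCN–CH2Cl2–H2O, 0 °C) gives the quinone directly. The fallback comes back at 4, and step 2 is not needed.

Step 2 (lowest risk). The concern is that contact with the basic oxide or with adsorbents starts the racemic isomerisation, contaminating 4 with racemic chromenol.

The fallback drops the discrete metal-oxide oxidation and the isolation of the quinone. It sets out from 3, which is first freed from its 2′Z isomer by chromatography under Ar. Compound 3 is placed in the solvent of step 3 with the step-3 catalyst and commercial 2,3-dimethyl-1,4-benzoquinone F6 (1.5 equiv). Amine-catalysed quinone/hydroquinone hydrogen exchange then takes place. The trialkylquinone is the weaker oxidant, so the equilibrium favours it, and the reduced oxidant is poorly soluble in toluene. Dehydrogenation is thereby coupled to the isomerisation. The fallback comes back to the route at 4, which is formed and consumed in the flask on its way through 5 to 6.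

**Further compounds**
F1 | step 3 | (S)-plastochromenol-8 | CC(C)=CCC/C(C)=C/CC/C(C)=C/CC/C(C)=C/CC/C(C)=C/CC/C(C)=C/CC/C(C)=C/CC/C(C)=C/CC[C@@]1(C)C=Cc2cc(O)c(C)c(C)c2O1
F2 | step 1 | solanesyl bromide (all-E) | CC(C)=CCC/C(C)=C/CC/C(C)=C/CC/C(C)=C/CC/C(C)=C/CC/C(C)=C/CC/C(C)=C/CC/C(C)=C/CC/C(C)=C/CBr
F3 | step 1 | 1,4-dimethoxy-2,3-dimethylbenzene | COc1ccc(OC)c(C)c1C
F4 | step 1 | (2,5-dimethoxy-3,4-dimethylphenyl)lithium | [Li]c1cc(OC)c(C)c(C)c1OC
F5 | step 1 | plastoquinol-9 dimethyl ether (all-E) | CC(C)=CCC/C(C)=C/CC/C(C)=C/CC/C(C)=C/CC/C(C)=C/CC/C(C)=C/CC/C(C)=C/CC/C(C)=C/CC/C(C)=C/Cc1cc(OC)c(C)c(C)c1OC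
F6 | step 2 | 2,3-dimethyl-1,4-benzoquinone | CC1=C(C)C(=O)C=CC1=O
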